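The earlier runs and the new flask stem from a simulated flask for an exercise, and the scatter is random.

Hours per turn of the catalyst are the measure for the next charge, which either keeps elm's free catalyst or rises to cedar's.

in all of them: substrate 0.10 M
- elm: reagent 0.095 M; capture agent 0.030 M; free catalyst 15 mM; the very flask that is asked about, followed so far
- cedar: reagent 0.095 M; capture agent 0.030 M; free catalyst 22 mM; run made earlier
- flask: reagent 0.0950 M; capture agent 0.0300 M; free catalyst 15 mM

| run | time / h | product / % | substrate / % |
|---|---|---|---|
| elm | 1.00 | 1.0 | 83.5 |
| elm | 3.00 | 6.6 | 80.2 |
| elm | 6.00 | 14.2 | 70.6 |
| elm | 10.0 | 22.9 | 62.1 |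
| cedar | 2.50 | 4.9 | 73.3 |
| cedar | 8.00 | 26.3 | 50.7 |
| cedar | 15.0 | 46.4 | 30.0 |
| cedar | 20.0 | 57.8 | 20.4 |

(readings scatter by 1 percentage point)

1. apparent order in free catalyst when 30% of the substrate are converted (percent change of the rate of making product for one percent more free catalyst charged)

- reactions considered so far: catalyst intermediate B -> catalyst intermediate C; reagent + catalyst intermediate A -> catalyst intermediate B; substrate + free catalyst -> catalyst intermediate A; catalyst intermediate C -> free catalyst + product; catalyst intermediate A + capture agent -> trapped intermediate

Elm passes 30% conversion between its third and fourth readings, where product gains 8.7 percentage points, and this gives 6.90 h. That number is the catalyst charged, as a fraction of the substrate charged, divided by the fraction of substrate made into product per hour: the turnover time, an inverse turnover frequency counted on catalyst charged.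

Cedar passes the same conversion between its first two readings and gives 5.65 h, which is shorter. Equal turnover times would mean first order, so the shortening reads as an order of 1.52. This is my own reckoning, and it is a loose one, since each reading is good to 1 point. Still, it favours cedar's charge.

The forecast stands at 1.12, above first order, on the ground that “extra catalyst holds more substrate as A, which has not consumed reagent”, so it favours the same charge. My loose reading of 1.52 stands higher than the forecast.

    catalyst intermediate B → catalyst intermediate C (k = 0.0335 min⁻¹)
    reagent + catalyst intermediate A → catalyst intermediate B (k = 0.0982 M⁻¹ min⁻¹)
    substrate + free catalyst → catalyst intermediate A (k = 8.09 M⁻¹ min⁻¹)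
    catalyst intermediate C → free catalyst + product (k = 0.00790 min⁻¹)
    catalyst intermediate A + capture agent → trapped intermediate (k = 0.0302 M⁻¹ min⁻¹)

The flask gives an apparent order of 1.3, inside the forecast's margin. Catalyst intermediate C, the form that releases product, has a lifetime of 2.11 h, which is 30.6% of elm's turnover time and 37.3% of cedar's. Free catalyst has a half-life of 0.0143 h with substrate as charged, far shorter than the 1.46 h of catalyst intermediate C, and after 6.41 h the flask holds 0.528% of its catalyst as free catalyst against 37.9% as catalyst intermediate C.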